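**Retrosynthetic overview**
- Feature: in the 4-aryl-6,7-dioxygenated 2-naphthoate, C1 and C4 of ring B are both benzylic to ring A and C2–C3 is a two-carbon acyl unit. Ring B is therefore an o-quinodimethane (C1, C8a, C4a, C4) plus a propiolate (C2≡C3) that already carries the (R)-danshensu ester.
- Eritrichin 13 ⇐ global hydrogenolysis of heptabenzyl naphthoate 12 ⇐ 1,4-dehydration of cis-1,4-dihydronaphthalen-1-ol 11 ⇐ photoenolisation/[4+2] (forms C1–C2 and C3–C4) of aldehyde 5 with propiolate 9.
- 5 ⇐ sp2–sp3 Suzuki–Miyaura coupling of bromoaldehyde 2 (from 1) with benzylic boronate 4 (from 3). This assembly uses base only, because acidic benzylation/formylation would invite cyclotriveratrylene-type self-condensation, benzyl ether migration and Bradsher cyclodehydration of 5.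
- 9 ⇐ Steglich esterification of tribenzyl (R)-danshensu 7 with propiolic acid 8. The only stereocentre of the target is bought with 6, and none of its bonds is ever broken.
- Ring order: ring A, the C4-aryl ring and the danshensu ring are bought. Ring B is the only ring formed (step 6) and is aromatised in step 7.

Key step: step 6

Assumption: 1, 3, 6 (as the free acid) and 8 are taken as catalogue chemicals; because the remote (R)-centre cannot distinguish the two faces of the diene, number 11 stands for the unseparated pair of cis adducts, drawn as the (1S,4R) isomer (its partner has both ring centres inverted, 1R,4S), and step 7 erases C1 and C4 in both.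

**Step 1**
Reactants: 1 3,4-bis(benzyloxy)benzaldehyde
Product: 2 4,5-bis(benzyloxy)-2-bromobenzaldehyde
Conditions: Br2 (1.1 equiv), NaOAc (1.5 equiv), AcOH/CH2Cl2, rt, dark
Reagents that add atoms: bromine, BrBr
Why: Electrophilic aromatic bromination, in which the 3-benzyloxy group (not tied up by conjugation with CHO) directs para to C6 as in the bromination of veratraldehyde, while the acetate buffer removes HBr so the benzyl ethers survive.

**Step 2**
Reactants: 3 3,4-bis(benzyloxy)benzyl chloride
Product: 4 2-[3,4-bis(benzyloxy)benzyl]-4,4,5,5-tetramethyl-1,3,2-dioxaborolane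
Conditions: B2pin2 (1.1 equiv), Pd(dba)2 (3 mol %), P(4-MeOC6H4)3 (6 mol %), KOAc (1.5 equiv), toluene, 50 °C
Reagents that add atoms: bis(pinacolato)diboron, CC1(C)OB(OC1(C)C)B1OC(C)(C)C(C)(C)O1
Why: Miyaura borylation of a benzylic chloride (oxidative addition, acetate-assisted transmetalation, reductive elimination) in a non-acidic, non-aqueous medium, so the ionisation-prone chloride neither solvolyses nor alkylates itself.

**Step 3**
Reactants: 2 4,5-bis(benzyloxy)-2-bromobenzaldehyde; 4 2-[3,4-bis(benzyloxy)benzyl]-4,4,5,5-tetramethyl-1,3,2-dioxaborolane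
Product: 5 4,5-bis(benzyloxy)-2-[3,4-bis(benzyloxy)benzyl]benzaldehyde
Conditions: PdCl2(dppf)·CH2Cl2 (5 mol %), K2CO3 (3 equiv), 1,4-dioxane/H2O (5:1), degassed, 85 °C; product stored under Ar in the dark
Reagents that add atoms: none
Why: sp2–sp3 Suzuki–Miyaura coupling, in which the ortho-formyl group accelerates oxidative addition, the position of CHO relative to the CH2 is fixed by the bromide, and the basic medium spares the acid-sensitive 2-benzylbenzaldehyde.

**Step 4**
Reactants: 6 (R)-danshensu, (R)-3-(3,4-dihydroxyphenyl)-2-hydroxypropanoic acid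
Product: 7 benzyl (R)-3-[3,4-bis(benzyloxy)phenyl]-2-hydroxypropanoate
Conditions: BnBr (3.3 equiv), K2CO3 (3.5 equiv), DMF, Ar, rt
Reagents that add atoms: benzyl bromide, BrCc1ccccc1
Why: Williamson-type O-alkylation, in which carbonate ionises only the two phenols and the carboxylic acid, so the secondary hydroxyl stays free and the (R)-centre, whose α-H is not acidic enough for carbonate at rt, is retained.

**Step 5**
Reactants: 7 benzyl (R)-3-[3,4-bis(benzyloxy)phenyl]-2-hydroxypropanoate; 8 propiolic acid
Product: 9 benzyl (R)-3-[3,4-bis(benzyloxy)phenyl]-2-(propioloyloxy)propanoate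
Conditions: 8 (1.3 equiv), DCC (1.3 equiv), DMAP (5 mol %), CH2Cl2, −20 → 0 °C
Reagents that add atoms: none
Why: Steglich esterification acylates the oxygen without breaking the C–O bond at the stereocentre (retention), and low temperature with only catalytic DMAP limits conjugate addition to the activated alkyne.

**Step 6**
Reactants: 5 4,5-bis(benzyloxy)-2-[3,4-bis(benzyloxy)benzyl]benzaldehyde; 9 benzyl (R)-3-[3,4-bis(benzyloxy)phenyl]-2-(propioloyloxy)propanoate
Product: 11 (R)-1-(benzyloxy)-3-[3,4-bis(benzyloxy)phenyl]-1-oxopropan-2-yl cis-(1S,4R)-6,7-bis(benzyloxy)-4-[3,4-bis(benzyloxy)phenyl]-1-hydroxy-1,4-dihydronaphthalene-2-carboxylate (drawn isomer of the pair of cis adducts, carried on unseparated), via (E,E)-hydroxy-o-quinodimethane 10 (not isolated)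
Conditions: hν (365 nm LED, or medium-pressure Hg lamp with λ > 340 nm filter), 5 (0.1 M), 9 (1.5 equiv, excess recovered), degassed toluene, Ar, 20 °C; chromatography on Et3N-deactivated silica
Reagents that add atoms: none
Why: Excitation of the aldehyde of 5 and 1,5-hydrogen transfer from the doubly benzylic CH2 to the carbonyl oxygen give a biradical that relaxes to the dienols; the Z-enol falls back to 5 by a thermal 1,5-shift, so only the long-lived (E,E)-dienol 10, with OH and aryl both outward and ring A dearomatised, is available for trapping. Diene 10 then adds to the electron-poor alkyne of 9 in a concerted, suprafacial, normal-demand intermolecular [4+2] cycloaddition that forms C1–C2 and C3–C4, closes the six-membered ring B and restores the aromaticity of ring A; the closest known reaction type is the photoenolisation/Diels–Alder trapping of 2-benzylbenzaldehydes with acetylenic esters. C1 and C4 are set relative to each other by the diene geometry alone, since two outward substituents must end cis, and an alkyne raises no endo/exo question. The remote (R)-centre of 9 is not expected to differentiate the diene faces, so the (1S,4R) and (1R,4S) cis adducts should form together as 11, which is harmless because both ring centres are erased in step 7. The selectivity that the step needs is regiochemical: the enol oxygen, the strongest donor on the diene, puts the largest HOMO coefficient on the aryl-bearing C4, which bonds to the unsubstituted, sterically smaller β-carbon of the propiolate (largest LUMO coefficient), so the ester lands on C2 next to the carbinol. Light above 340 nm is absorbed only by 5, so the aryl benzyl ethers and 9 stay in the ground state, and the neutral medium leaves the α-acyloxy ester stereocentre untouched.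

**Step 7**
Reactants: 11 cis-1-hydroxy-4-aryl-1,4-dihydronaphthalene-2-carboxylate adduct (both cis diastereomers together)
Product: 12 (R)-1-(benzyloxy)-3-[3,4-bis(benzyloxy)phenyl]-1-oxopropan-2-yl 6,7-bis(benzyloxy)-4-[3,4-bis(benzyloxy)phenyl]-2-naphthoate (heptabenzyl eritrichin)
Conditions: p-TsOH·H2O (10 mol %), toluene, rt → 50 °C
Reagents that add atoms: none
Why: Acid-catalysed 1,4-dehydration (E1), in which ionisation at C1 gives a benzylic cation stabilised by the para C6 benzyloxy group and loss of the doubly benzylic, allylic C4–H aromatises ring B with release of one molecule of water, so both cis diastereomers converge on 12 without oxidant or base and the side-chain (R)-centre is not endangered.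

**Step 8**
Reactants: 12 heptabenzyl eritrichin
Product: 13 eritrichin, (R)-configured
Conditions: H2 (1 atm), 10 % Pd/C, THF/MeOH (1:1), rt; filtration and concentration under Ar
Reagents that add atoms: none
Why: Catalytic hydrogenolysis cleaves the six aryl benzyl ethers and the benzyl ester, whereas the naphthoate C–O bond at the stereocentre is only homobenzylic and the naphthalene is not reduced at 1 atm, so the (R)-centre is delivered unchanged under neutral conditions.

**Compound list**
1 | 3,4-bis(benzyloxy)benzaldehyde | O=Cc1ccc(OCc2ccccc2)c(OCc2ccccc2)c1 | starting material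
2 | 4,5-bis(benzyloxy)-2-bromobenzaldehyde | O=Cc1cc(OCc2ccccc2)c(OCc2ccccc2)cc1Br | intermediate
3 | 3,4-bis(benzyloxy)benzyl chloride | ClCc1ccc(OCc2ccccc2)c(OCc2ccccc2)c1 | starting material
4 | 2-[3,4-bis(benzyloxy)benzyl]-4,4,5,5-tetramethyl-1,3,2-dioxaborolane | CC1(C)OB(Cc2ccc(OCc3ccccc3)c(OCc3ccccc3)c2)OC1(C)C | intermediate
5 | 4,5-bis(benzyloxy)-2-[3,4-bis(benzyloxy)benzyl]benzaldehyde | O=Cc1cc(OCc2ccccc2)c(OCc2ccccc2)cc1Cc1ccc(OCc2ccccc2)c(OCc2ccccc2)c1 | intermediate
6 | (R)-danshensu, (R)-3-(3,4-dihydroxyphenyl)-2-hydroxypropanoic acid | O[C@H](Cc1ccc(O)c(O)c1)C(=O)O | starting material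
7 | benzyl (R)-3-[3,4-bis(benzyloxy)phenyl]-2-hydroxypropanoate | O[C@H](Cc1ccc(OCc2ccccc2)c(OCc2ccccc2)c1)C(=O)OCc1ccccc1 | intermediate
8 | propiolic acid | C#CC(=O)O | starting material
9 | benzyl (R)-3-[3,4-bis(benzyloxy)phenyl]-2-(propioloyloxy)propanoate | C#CC(=O)O[C@H](Cc1ccc(OCc2ccccc2)c(OCc2ccccc2)c1)C(=O)OCc1ccccc1 | intermediate
10 | (E,E)-hydroxy-o-quinodimethane (photoenol of 5; OH and aryl both outward) | O/C=C1\C=C(OCc2ccccc2)C(OCc2ccccc2)=C/C1=C\c1ccc(OCc2ccccc2)c(OCc2ccccc2)c1 | intermediate (not isolated)
11 | (R)-1-(benzyloxy)-3-[3,4-bis(benzyloxy)phenyl]-1-oxopropan-2-yl (1S,4R)-6,7-bis(benzyloxy)-4-[3,4-bis(benzyloxy)phenyl]-1-hydroxy-1,4-dihydronaphthalene-2-carboxylate (cis; drawn isomer of the pair of cis adducts, the partner being 1R,4S) | O=C(O[C@H](Cc1ccc(OCc2ccccc2)c(OCc2ccccc2)c1)C(=O)OCc1ccccc1)C1=C[C@H](c2ccc(OCc3ccccc3)c(OCc3ccccc3)c2)c2cc(OCc3ccccc3)c(OCc3ccccc3)cc2[C@@H]1O | intermediate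
12 | (R)-1-(benzyloxy)-3-[3,4-bis(benzyloxy)phenyl]-1-oxopropan-2-yl 6,7-bis(benzyloxy)-4-[3,4-bis(benzyloxy)phenyl]-2-naphthoate | O=C(O[C@H](Cc1ccc(OCc2ccccc2)c(OCc2ccccc2)c1)C(=O)OCc1ccccc1)c1cc(-c2ccc(OCc3ccccc3)c(OCc3ccccc3)c2)c2cc(OCc3ccccc3)c(OCc3ccccc3)cc2c1 | intermediate
13 | eritrichin | O=C(O[C@H](Cc1ccc(O)c(O)c1)C(=O)O)c1cc(-c2ccc(O)c(O)c2)c2cc(O)c(O)cc2c1 | target

**Total step count:** 8.
**Longest linear sequence:** 5 steps (1, 3, 6, 7, 8). The branches through steps 2, 3 and through steps 4, 5 are equally long.

**Steps most likely to fail**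

1. Step 6. The alkyne is only mono-activated and may trap the dienol too slowly. Reketonisation, electrocyclic closure of the dienol, capture by residual oxygen and secondary photolysis of the adduct could then take over. The aryl donor on C4 may also erode the regioselectivity.
   The fallback separates the photochemistry from the cycloaddition and sets out from 5. Irradiation (λ > 340 nm) in degassed benzene saturated with SO2 should intercept 10 by fast cheletropic addition. This gives the storable racemic cis-5,6-bis(benzyloxy)-3-[3,4-bis(benzyloxy)phenyl]-1-hydroxy-1,3-dihydrobenzo[c]thiophene 2,2-dioxide F1.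
   Heating F1 with 9 in concentrated toluene solution at 80–110 °C, in the dark and under a slow argon purge, extrudes SO2 and regenerates the same (E,E)-dienol 10 thermally. The dienol then meets a high dienophile concentration with no light present. The sequence comes back to the route at 11. Any material already dehydrated by the heat simply passes through step 7 with it.

2. Step 5. DMAP or the alcohol may add in conjugate fashion to the activated propiolic acid, which may then oligomerise. Acyl migration to the N-acylurea is also possible because the α-hydroxy ester is a weak nucleophile.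
   The fallback masks the alkyne terminus and sets out from 7. Steglich esterification with commercial 3-(trimethylsilyl)propiolic acid (DCC, DMAP, CH2Cl2, 0 °C), whose silyl group shields the β-carbon, should give benzyl (R)-3-[3,4-bis(benzyloxy)phenyl]-2-{[3-(trimethylsilyl)propioloyl]oxy}propanoate F2. Protodesilylation with TBAF buffered by AcOH (THF, −20 °C) comes back to the route at 9.

3. Step 3. Transmetalation of the sp3 boronate may be slow, with protodeboronation and homocoupling of the benzylic partner.
   The fallback reverses the polarity of the coupling and sets out from 2. Miyaura borylation (B2pin2, PdCl2(dppf), KOAc, dioxane, 80 °C) should give 4,5-bis(benzyloxy)-2-(4,4,5,5-tetramethyl-1,3,2-dioxaborolan-2-yl)benzaldehyde F3, whose sp2 boronate transmetalates readily. F3 is then coupled with the benzylic chloride 3 as the electrophile (Pd(PPh3)4, K3PO4, toluene/H2O 10:1, 80 °C). This comes back to the route at 5 and makes step 2 unnecessary.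

**Further compounds**
F1 | step 6 | cis-5,6-bis(benzyloxy)-3-[3,4-bis(benzyloxy)phenyl]-1-hydroxy-1,3-dihydrobenzo[c]thiophene 2,2-dioxide (racemic, one enantiomer drawn) | O[C@@H]1c2cc(OCc3ccccc3)c(OCc3ccccc3)cc2[C@H](c2ccc(OCc3ccccc3)c(OCc3ccccc3)c2)S1(=O)=O
F2 | step 5 | benzyl (R)-3-[3,4-bis(benzyloxy)phenyl]-2-{[3-(trimethylsilyl)propioloyl]oxy}propanoate | C[Si](C)(C)C#CC(=O)O[C@H](Cc1ccc(OCc2ccccc2)c(OCc2ccccc2)c1)C(=O)OCc1ccccc1
F3 | step 3 | 4,5-bis(benzyloxy)-2-(4,4,5,5-tetramethyl-1,3,2-dioxaborolan-2-yl)benzaldehyde | O=Cc1cc(OCc2ccccc2)c(OCc2ccccc2)cc1B1OC(C)(C)C(C)(C)O1
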